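Does raising the protonated nucleophile from theta to zeta change the part of the electrophile that has reacted by 5 percentage points or more?

| setting | zeta | epsilon | theta |
|---|---|---|---|
| electrophile | 0.25 M | 0.25 M | 0.25 M |
| protonated nucleophile | 1.10 M | 0.750 M | 0.500 M |
| gas | 29 mM (held) | 29 mM (held) | 29 mM (held) |
| time | 40 s | 40 s | 40 s |

    gas ⇌ free base, rate k1*(csat - [free base]) (k1 = 0.177 s⁻¹, csat = 29 mM)
    electrophile ⇌ dormant form (K2 = 0.425, k2 = 0.0973 s⁻¹)
    acid set free + free base ⇌ salt of the base (K3 = 1.16 × 10⁵ L mol⁻¹, k3 = 0.579 L mol⁻¹ s⁻¹)
    electrophile + nucleophile ⇌ acid set free + product (K4 = 1.4, k4 = 2.13 L mol⁻¹ s⁻¹)
    nucleophile + acid set free ⇌ protonated nucleophile, settled at all times (K5 = 44700 L mol⁻¹)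

* part of the electrophile that has reacted at the end, zeta
* part of the electrophile that has reacted at the end, epsilon
* part of the electrophile that has reacted at the end, theta
* what raising the concentration of protonated nucleophile from its lowest to its highest value here does to the part of the electrophile that has reacted (changes below 5 percentage points count as none) (no change / it falls / it rises)

- at the start none of free base is dissolved
- what has gone from electrophile into another species counts as reacted, even if it can come back
- run time (zeta): 40 s

The gas line comes first: free base fills with a half-life of 3.92 s, shorter than the run, so I count it as present from early on.

Electrophile and dormant form relax with a half-life of 2.12 s, also shorter than the run, so I hold the dormant form at 0.425 times the electrophile. The electrophile is the limiting reagent, so I write its balance in fractions of the charge: electrophile, dormant form and product add up to the whole. This gives the parked share, the part of the electrophile not turned into product that sits as dormant form at balance: 29.8%. The reacted part is then the parked share plus 70.2% of the product fraction.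

With free base at its saturation value, the salt line drains acid with a half-life of 41.3 s, about the length of the run. I leave it out and accept a rough figure.

But the product still needs a number. Zeta, epsilon and theta charge the same electrophile, so nucleophile has the same forward half-life in each, 1.30 s, way back not counted, shorter than the run, so I take the product step to balance. Each product then stands for 2 acid, one from the step and one left behind by the nucleophile it used, and nucleophile times acid equals protonated nucleophile over 44700 L mol⁻¹. With electrophile at 70.2% of its charge, a cube root gives product fractions of 4.59% in zeta, 4.04% in epsilon and 3.53% in theta. So I commit to 33.0%, 32.7% and 32.3%, a spread of 0.70 points, which is less than the margin.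

The forecast stands a little above mine, at 33.5%, 33.1% and 32.6% with no change, and it opens with “The fast dormant equilibrium dominates”.

The simulation gives 33.6% for zeta, 33.1% for epsilon and 32.6% for theta, a change of 0.95 points, which counts as no change. In zeta at 40.0 s, the dormant form holds 28.3% of the charge and the product 5.27%. A flask like theta but with 0.10 M of electrophile holds 6.47% of its charge as product at 40.0 s. The parked share turns that into 34.3%, and that flask reads 34.4%.

The constants were set for the occasion; the rest is arithmetic.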